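**Retrosynthetic overview**

1. The target is traced back, through hydrogenolysis of two benzyl ethers and Markovnikov hydration of the prenyl alkene, to 2',4'-di-O-benzyl-8-prenyl-5,7-dihydroxyisoflavone.
2. Ring A is an acylphloroglucinol: the oxygen-bearing carbons C5, C7 and C8a alternate with C4a, C6 and C8, as in a folded 1,3-polycarbonyl chain. It is cut at C5–C6 (intramolecular Claisen condensation, then aromatisation) to a 4-pyranone with CO2Me on C4a and a CH(prenyl)C(O)CH3 chain on C8a, so the prenyl group is fixed on C8 before ring A exists.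
3. That chain is grown from the 2-methyl group of the pyranone: lateral C-acetylation, then C-prenylation of the activated methylene.
4. The pyranone (ring C) comes from a triketo ester (arylacetyl chloride plus methyl acetoacetate) and DMF dimethyl acetal; ring B is bought as 2,4-dihydroxyphenylacetic acid.
5. Order of rings: ring B (purchased), ring C (step 4), ring A (step 7).

Key step: step 7

Assumption: the key-step precursor is racemic and its SMILES shows one enantiomer; the centre is lost on aromatisation. The triketo ester and the β-dicarbonyl compounds are drawn as keto forms although they should be largely enolised.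

**Route**

Step 1
Reactants: 1 2,4-dihydroxyphenylacetic acid; 2 benzyl bromide
Product: 3 benzyl [2,4-bis(benzyloxy)phenyl]acetate
Conditions: BnBr (3.3 equiv), K2CO3, DMF, 60 °C
Reagents that add atoms: benzyl bromide, BrCc1ccccc1
Why: Williamson O-alkylation of both phenoxides and of the carboxylate should give the tribenzyl compound, the basic medium keeping the 2-hydroxyarylacetic acid from lactonising.

Step 2
Reactants: 3 benzyl [2,4-bis(benzyloxy)phenyl]acetate
Product: 4 [2,4-bis(benzyloxy)phenyl]acetic acid
Conditions: LiOH·H2O, THF/MeOH/H2O, 50 °C; then 1 M HCl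
Reagents that add atoms: lithium hydroxide, [Li+].[OH-]
Why: Saponification of the benzyl ester should free the acid while the two aryl benzyl ethers are inert to hydroxide.

Step 3
Reactants: 4 [2,4-bis(benzyloxy)phenyl]acetic acid; 5 methyl acetoacetate
Product: 7 methyl 2-acetyl-4-[2,4-bis(benzyloxy)phenyl]-3-oxobutanoate, via arylacetyl chloride 6 (not isolated)
Conditions: (COCl)2, cat. DMF, CH2Cl2, 0 °C to rt, evaporate; then 5, MgCl2, pyridine, CH2Cl2, 0 °C to rt; 1 M HCl
Reagents that add atoms: methyl acetoacetate, COC(=O)CC(C)=O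
Why: The acid chloride should acylate the chelated magnesium enolate of the β-keto ester at carbon (soft-enolisation C-acylation with MgCl2 and pyridine), giving the triketo ester in one operation.

Step 4
Reactants: 7 methyl 2-acetyl-4-[2,4-bis(benzyloxy)phenyl]-3-oxobutanoate; 8 N,N-dimethylformamide dimethyl acetal
Product: 10 methyl 5-[2,4-bis(benzyloxy)phenyl]-2-methyl-4-oxo-4H-pyran-3-carboxylate, via enaminone 9 (not isolated)
Conditions: Me2NCH(OMe)2 (1.3 equiv), PhMe, 70 °C; then AcOH, 70 °C
Reagents that add atoms: N,N-dimethylformamide dimethyl acetal, COC(OC)N(C)C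
Why: The amide acetal should condense at the benzylic methylene, the most acidic C–H outside the enolised tricarbonyl core, and the enol oxygen of the acetyl group then displaces dimethylamine by 6-endo addition–elimination (enaminone route to 4-pyranones, as in isoflavone synthesis from deoxybenzoins).

Step 5
Reactants: 10 methyl 5-[2,4-bis(benzyloxy)phenyl]-2-methyl-4-oxo-4H-pyran-3-carboxylate; 11 1-acetylimidazole
Product: 12 methyl 5-[2,4-bis(benzyloxy)phenyl]-4-oxo-2-(2-oxopropyl)-4H-pyran-3-carboxylate
Conditions: LiN(SiMe3)2 (2.05 equiv), THF, −78 °C; 11 (1.1 equiv), −78 to −40 °C; AcOH, −78 °C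
Reagents that add atoms: 1-acetylimidazole, CC(=O)n1ccnc1
Why: Lateral deprotonation of the 2-methyl group (vinylogous to the C4 carbonyl and the C3 ester) gives a dienolate that should be C-acylated at the exocyclic carbon by the acyl imidazole (Claisen-type acylation), the second equivalent of base storing the more acidic product as its enolate while the absence of a third equivalent keeps the ring closure of step 7 from starting.

Step 6
Reactants: 12 methyl 5-[2,4-bis(benzyloxy)phenyl]-4-oxo-2-(2-oxopropyl)-4H-pyran-3-carboxylate; 13 prenyl bromide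
Product: 14 methyl 5-[2,4-bis(benzyloxy)phenyl]-2-(6-methyl-2-oxohept-5-en-3-yl)-4-oxo-4H-pyran-3-carboxylate (racemic; the (3R) enantiomer is drawn)
Conditions: 13 (1.1 equiv), K2CO3, acetone, rt
Reagents that add atoms: prenyl bromide, CC(C)=CCBr
Why: C-alkylation of the stabilised enolate of the doubly activated methylene with a soft allylic bromide (as in acetoacetate alkylation) should place the prenyl group on the future C8; the new stereocentre forms without control, which is of no consequence.

Step 7
Reactants: 14 methyl 5-[2,4-bis(benzyloxy)phenyl]-2-(6-methyl-2-oxohept-5-en-3-yl)-4-oxo-4H-pyran-3-carboxylate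
Product: 15 3-[2,4-bis(benzyloxy)phenyl]-5,7-dihydroxy-8-(3-methylbut-2-en-1-yl)-4H-chromen-4-one (2',4'-di-O-benzyl-2,3-dehydrokievitone)
Conditions: LiN(SiMe3)2 (3.5 equiv), THF, −78 to 0 °C; then 1 M HCl
Reagents that add atoms: none
Why: LiN(SiMe3)2 should first remove the C8 proton (α to the ketone and vinylogous to the C4 carbonyl) and then a proton of the terminal methyl C6; the C6 carbanion of this dianion adds to the C5 ester carbonyl, methoxide leaves, and the cyclic triketone enolises to the 5,7-diphenolate, which makes the sequence irreversible. The closest known reaction type is the biomimetic Claisen cyclisation and aromatisation of polyanions of 1,3-polycarbonyl chains to acylphloroglucinols, with the pyranone here standing for the acyl part. Ring A closes in a 6-exo-trig mode through C6, C7, C8, C8a, C4a and C5. No stereocentre is formed, and the racemic centre of 14 becomes the aromatic carbon C8. The step needs attack on the ester and not at C2 or C4 of the pyranone: the silylamide is non-nucleophilic, the ester is the only carbonyl the in-plane chain can reach without forming a bridged ring, and its twist out of conjugation between the C4 carbonyl and the branched C8a substituent should keep it electrophilic. The position of the prenyl group is not at issue because it was fixed on C8 in step 6.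

Step 8
Reactants: 15 3-[2,4-bis(benzyloxy)phenyl]-5,7-dihydroxy-8-(3-methylbut-2-en-1-yl)-4H-chromen-4-one
Product: 16 3-[2,4-bis(benzyloxy)phenyl]-5,7-dihydroxy-8-(3-hydroxy-3-methylbutyl)-4H-chromen-4-one
Conditions: Co(acac)2 (20 mol %), PhSiH3, O2 (1 atm), THF/i-PrOH, rt
Reagents that add atoms: dioxygen, O=O
Why: In this Mukaiyama hydration, hydrogen-atom transfer from a cobalt hydride to the electron-rich trisubstituted alkene should give the tertiary radical, which is trapped by O2 and reduced by the silane to the Markovnikov tertiary alcohol, while the pyranone double bond and the benzyl ethers are inert.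

Step 9
Reactants: 16 3-[2,4-bis(benzyloxy)phenyl]-5,7-dihydroxy-8-(3-hydroxy-3-methylbutyl)-4H-chromen-4-one
Product: 17 3-(2,4-dihydroxyphenyl)-5,7-dihydroxy-8-(3-hydroxy-3-methylbutyl)-4H-chromen-4-one (2,3-dehydrokievitone hydrate)
Conditions: H2 (1 atm), 10% Pd/C, EtOAc/MeOH, rt, stopped at full debenzylation
Reagents that add atoms: none
Why: Hydrogenolysis of the two aryl benzyl ethers over Pd/C under neutral conditions should leave the tertiary alcohol untouched, and the C2=C3 bond of the isoflavone, which reduces far more slowly, is kept by stopping the reaction once debenzylation is complete.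

**Compound list**

1 | 2,4-dihydroxyphenylacetic acid | OC(=O)Cc1ccc(O)cc1O | starting material
2 | benzyl bromide | BrCc1ccccc1 | starting material
3 | benzyl [2,4-bis(benzyloxy)phenyl]acetate | O=C(OCc1ccccc1)Cc1ccc(OCc2ccccc2)cc1OCc1ccccc1 | intermediate
4 | [2,4-bis(benzyloxy)phenyl]acetic acid | OC(=O)Cc1ccc(OCc2ccccc2)cc1OCc1ccccc1 | intermediate
5 | methyl acetoacetate | COC(=O)CC(C)=O | starting material
6 | [2,4-bis(benzyloxy)phenyl]acetyl chloride | ClC(=O)Cc1ccc(OCc2ccccc2)cc1OCc1ccccc1 | intermediate (not isolated)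
7 | methyl 2-acetyl-4-[2,4-bis(benzyloxy)phenyl]-3-oxobutanoate | COC(=O)C(C(C)=O)C(=O)Cc1ccc(OCc2ccccc2)cc1OCc1ccccc1 | intermediate
8 | N,N-dimethylformamide dimethyl acetal | COC(OC)N(C)C | starting material
9 | methyl 2-acetyl-4-[2,4-bis(benzyloxy)phenyl]-5-(dimethylamino)-3-oxopent-4-enoate (alkene geometry not defined) | COC(=O)C(C(C)=O)C(=O)C(=CN(C)C)c1ccc(OCc2ccccc2)cc1OCc1ccccc1 | intermediate (not isolated)
10 | methyl 5-[2,4-bis(benzyloxy)phenyl]-2-methyl-4-oxo-4H-pyran-3-carboxylate | COC(=O)c1c(C)occ(-c2ccc(OCc3ccccc3)cc2OCc2ccccc2)c1=O | intermediate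
11 | 1-acetylimidazole | CC(=O)n1ccnc1 | starting material
12 | methyl 5-[2,4-bis(benzyloxy)phenyl]-4-oxo-2-(2-oxopropyl)-4H-pyran-3-carboxylate | COC(=O)c1c(CC(C)=O)occ(-c2ccc(OCc3ccccc3)cc2OCc2ccccc2)c1=O | intermediate
13 | prenyl bromide (1-bromo-3-methylbut-2-ene) | CC(C)=CCBr | starting material
14 | methyl 5-[2,4-bis(benzyloxy)phenyl]-2-[(3R)-6-methyl-2-oxohept-5-en-3-yl]-4-oxo-4H-pyran-3-carboxylate (racemic, one enantiomer drawn) | COC(=O)c1c([C@@H](CC=C(C)C)C(C)=O)occ(-c2ccc(OCc3ccccc3)cc2OCc2ccccc2)c1=O | intermediate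
15 | 3-[2,4-bis(benzyloxy)phenyl]-5,7-dihydroxy-8-(3-methylbut-2-en-1-yl)-4H-chromen-4-one | CC(C)=CCc1c(O)cc(O)c2c(=O)c(-c3ccc(OCc4ccccc4)cc3OCc3ccccc3)coc12 | intermediate
16 | 3-[2,4-bis(benzyloxy)phenyl]-5,7-dihydroxy-8-(3-hydroxy-3-methylbutyl)-4H-chromen-4-one | CC(C)(O)CCc1c(O)cc(O)c2c(=O)c(-c3ccc(OCc4ccccc4)cc3OCc3ccccc3)coc12 | intermediate
17 | 3-(2,4-dihydroxyphenyl)-5,7-dihydroxy-8-(3-hydroxy-3-methylbutyl)-4H-chromen-4-one (2,3-dehydrokievitone hydrate) | CC(C)(O)CCc1c(O)cc(O)c2c(=O)c(-c3ccc(O)cc3O)coc12 | target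

**Step count**

Total steps: 9. Longest linear sequence: 9 steps (from 1 to 17).

**Steps most likely to fail**

1. Step 7. The dianion may form but not close, because the C5 ester is shielded by its two neighbours and carries part of the charge of the C8 anion, or the base may bring about opening of the pyranone by conjugate addition at C2. The fallback sets out from 4 and comes back at 15; it buys ring A and fixes the prenyl group on C8 by two consecutive [3,3] shifts.
   - Friedel–Crafts acylation of phloroglucinol with acid 4 (BF3·OEt2, 70 °C) should give 2-[2,4-bis(benzyloxy)phenyl]-1-(2,4,6-trihydroxyphenyl)ethan-1-one F1.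
   - Ring C is closed with DMF, BF3·OEt2 and MsCl to give 3-[2,4-bis(benzyloxy)phenyl]-5,7-dihydroxy-4H-chromen-4-one F2.
   - Selective acetylation of the free 7-OH (Ac2O, pyridine, 0 °C; the chelated 5-OH is left) gives 3-[2,4-bis(benzyloxy)phenyl]-5-hydroxy-4-oxo-4H-chromen-7-yl acetate F3.
   - Mitsunobu etherification of the 5-OH with 3-methylbut-2-en-1-ol (PPh3, DIAD, THF) gives 3-[2,4-bis(benzyloxy)phenyl]-5-[(3-methylbut-2-en-1-yl)oxy]-4-oxo-4H-chromen-7-yl acetate F4.
   - The para-Claisen–Cope rearrangement promoted by Eu(fod)3 [tris(6,6,7,7,8,8,8-heptafluoro-2,2-dimethyloctane-3,5-dionato)europium] in CHCl3 at 60 °C moves the prenyl group from O5 by way of C6 to C8 and should give 3-[2,4-bis(benzyloxy)phenyl]-5-hydroxy-8-(3-methylbut-2-en-1-yl)-4-oxo-4H-chromen-7-yl acetate F5.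
   - K2CO3 in MeOH removes the acetate and returns to 15.

2. Step 4. The amide acetal may condense at the acetyl methyl instead of the benzylic methylene, the acetyl group may be lost by retro-Claisen cleavage under the action of liberated methanol and dimethylamine, or the acidic enol may be O-methylated. The fallback sets out from 5 and comes back at 10; the pyranone is built with no regiochemical choice and the aryl group is attached last by cross-coupling.
   - C-acylation of the magnesium enolate of 5 with (E)-3-ethoxyacryloyl chloride (MgCl2, pyridine, CH2Cl2) should give methyl (4E)-2-acetyl-5-ethoxy-3-oxopent-4-enoate F6.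
   - TFA closes it with loss of ethanol to methyl 2-methyl-4-oxo-4H-pyran-3-carboxylate F7.
   - Iodination at C5, the enol-ether carbon α to the ketone (I2, PhI(OCOCF3)2, pyridine, CH2Cl2), gives methyl 5-iodo-2-methyl-4-oxo-4H-pyran-3-carboxylate F8.
   - Suzuki–Miyaura coupling with purchased 2,4-bis(benzyloxy)phenylboronic acid (Pd(PPh3)4, Na2CO3, DME/H2O, 80 °C) returns to 10.

3. Step 5. The dienolate may be acylated on oxygen, the lateral anion may add to C6 of a second pyranone, or ring A may close early to the isoflavone lacking the prenyl group if more than two equivalents of base are present. The fallback sets out from 4 and comes back at 12; the acetonyl group is brought in masked form with the β-keto ester, so no lateral acylation is needed.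
   - Crossed Claisen condensation of purchased ethyl (2-methyl-1,3-dioxolan-2-yl)acetate with the lithium enolate of methyl acetate (LiN(i-Pr)2, THF, −78 °C to rt) should give methyl 4-(2-methyl-1,3-dioxolan-2-yl)-3-oxobutanoate F9.
   - F9 is C-acylated with acid chloride 6, made from 4 as in step 3 (MgCl2, pyridine), to methyl 2-{[2,4-bis(benzyloxy)phenyl]acetyl}-4-(2-methyl-1,3-dioxolan-2-yl)-3-oxobutanoate F10.
   - Condensation with 8 and closure in AcOH, as in step 4 (the methylene next to the ketal is less acidic and more hindered than the benzylic one), gives methyl 5-[2,4-bis(benzyloxy)phenyl]-2-[(2-methyl-1,3-dioxolan-2-yl)methyl]-4-oxo-4H-pyran-3-carboxylate F11.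
   - Aqueous HCl in acetone removes the ketal and returns to 12.

**Further compounds**

F1 | step 7 | 2-[2,4-bis(benzyloxy)phenyl]-1-(2,4,6-trihydroxyphenyl)ethan-1-one | O=C(Cc1ccc(OCc2ccccc2)cc1OCc1ccccc1)c1c(O)cc(O)cc1O
F2 | step 7 | 3-[2,4-bis(benzyloxy)phenyl]-5,7-dihydroxy-4H-chromen-4-one | O=c1c(-c2ccc(OCc3ccccc3)cc2OCc2ccccc2)coc2cc(O)cc(O)c12
F3 | step 7 | 3-[2,4-bis(benzyloxy)phenyl]-5-hydroxy-4-oxo-4H-chromen-7-yl acetate | CC(=O)Oc1cc(O)c2c(=O)c(-c3ccc(OCc4ccccc4)cc3OCc3ccccc3)coc2c1
F4 | step 7 | 3-[2,4-bis(benzyloxy)phenyl]-5-[(3-methylbut-2-en-1-yl)oxy]-4-oxo-4H-chromen-7-yl acetate | CC(=O)Oc1cc(OCC=C(C)C)c2c(=O)c(-c3ccc(OCc4ccccc4)cc3OCc3ccccc3)coc2c1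
F5 | step 7 | 3-[2,4-bis(benzyloxy)phenyl]-5-hydroxy-8-(3-methylbut-2-en-1-yl)-4-oxo-4H-chromen-7-yl acetate | CC(=O)Oc1cc(O)c2c(=O)c(-c3ccc(OCc4ccccc4)cc3OCc3ccccc3)coc2c1CC=C(C)C
F6 | step 4 | methyl (4E)-2-acetyl-5-ethoxy-3-oxopent-4-enoate | CCO/C=C/C(=O)C(C(C)=O)C(=O)OC
F7 | step 4 | methyl 2-methyl-4-oxo-4H-pyran-3-carboxylate | COC(=O)c1c(C)occc1=O
F8 | step 4 | methyl 5-iodo-2-methyl-4-oxo-4H-pyran-3-carboxylate | COC(=O)c1c(C)occ(I)c1=O
F9 | step 5 | methyl 4-(2-methyl-1,3-dioxolan-2-yl)-3-oxobutanoate | COC(=O)CC(=O)CC1(C)OCCO1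
F10 | step 5 | methyl 2-{[2,4-bis(benzyloxy)phenyl]acetyl}-4-(2-methyl-1,3-dioxolan-2-yl)-3-oxobutanoate | COC(=O)C(C(=O)CC1(C)OCCO1)C(=O)Cc1ccc(OCc2ccccc2)cc1OCc1ccccc1
F11 | step 5 | methyl 5-[2,4-bis(benzyloxy)phenyl]-2-[(2-methyl-1,3-dioxolan-2-yl)methyl]-4-oxo-4H-pyran-3-carboxylate | COC(=O)c1c(CC2(C)OCCO2)occ(-c2ccc(OCc3ccccc3)cc2OCc2ccccc2)c1=O
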